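Tuesday's flask had 2.21 times Thursday's partner, and at 40.0 min it holds 2.01 times Thursday's intermediate A. That comparison suggests one number to freeze.

| flask | substrate | partner | third reagent | solid second reagent | remark | time |
|---|---|---|---|---|---|---|
| Thursday's | 0.050 M (in portions, 4) | 0.034 M | 0.030 M | 0.055 M | run made earlier; portions every 12 min |  |
| Tuesday's | 0.050 M (in portions, 4) | 0.075 M | 0.030 M | 0.055 M | run made earlier; portions every 12 min |  |
| flask | 0.050 M (in portions, 4) | 0.0500 M | 0.0300 M | 0.0550 M | the portions of substrate follow each other after 12 min, the first at the start | 1.0 h |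

| run | time / min | substrate / % | intermediate A / % | target / % |
|---|---|---|---|---|
| Thursday's | 3.00 | 23.2 | 1.3 | 0.9 |
| Thursday's | 10.0 | 21.2 | 4.1 | 0 |
| Thursday's | 15.0 | 44.7 | 6.5 | 1.1 |
| Thursday's | 25.0 | 65.5 | 9.5 | 0 |
| Thursday's | 40.0 | 84.7 | 15.4 | 0.1 |
| Tuesday's | 3.00 | 21.8 | 2.7 | 0 |
| Tuesday's | 5.00 | 20.3 | 5.4 | 0.3 |
| Tuesday's | 10.0 | 17.8 | 7.8 | 0 |
| Tuesday's | 20.0 | 35.0 | 15.5 | 0 |
| Tuesday's | 40.0 | 69.3 | 31.0 | 0.1 |

(scatter of a reading: 0.5 percentage points)

1. concentration of substrate at 1.0 h, in M
2. concentration of intermediate A at 1.0 h, in M

- the earlier runs were read with a standard deviation of 0.5 percentage points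
- at the start none of the solid second reagent is in solution

In the last row of each table, substrate and intermediate A add up to the whole charge within the scatter, and target stays near nothing. Intermediate A per partner charged is 0.226 on Thursday and 0.207 on Tuesday, so I take the mean, 0.217.

The asked time lies beyond these rows, so I read the substrate column against the intermediate A column on Tuesday. Intermediate A gained per minute per substrate standing, a pseudo-first-order constant, is 0.0394 min⁻¹ in the first rows and 0.0149 min⁻¹ in the last two. It therefore fades with a half-life of about 17.8 min, which is 0.0390 min⁻¹ as a decay constant.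

The last portion goes in at 36.0 min; after that no substrate is added, and what stands keeps falling as it turns into intermediate A. My reckoning leaves that fall of substrate out and lets the gain fade at the pace just read. I let Tuesday's late slope of the share, 0.00517 min⁻¹, decay at that pace. The capture share, the intermediate A held at 1.0 h per partner charged, then comes to 0.288. My reckoning is 0.0144 M of intermediate A and 0.0356 M of substrate.

The forecast says 0.0338 M and 0.016 M, higher in intermediate A than mine, on the ground that “the step is zero order in substrate”.

The flask gives 0.0361 M of substrate and 0.0131 M of intermediate A, a capture share of 0.262.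

    substrate + partner → intermediate A (k = 0.576 L mol⁻¹ min⁻¹)
    second reagent + intermediate A → intermediate B (k = 0.142 L mol⁻¹ min⁻¹)
    third reagent + intermediate B → target (k = 1.68 L mol⁻¹ min⁻¹)
    substrate + second reagent → side product (k = 0.0118 L mol⁻¹ min⁻¹)
    partner → decomposed reagent (k = 0.0277 min⁻¹)
    solid second reagent ⇌ second reagent, rate k6*(cs6 - [second reagent]) while solid is left; crystals form when [second reagent] > cs6 (solubility = 9.20 mM, k = 0.535 min⁻¹)

At 0.251 h in this flask, partner goes into decomposed reagent 2.3 times as fast as into intermediate A. Its half-life by that decomposition alone is 0.42 h, shorter than the 1.0 h of the run, and 7.5 % of the partner is left at the end. For the neighbour flask with 0.020 M of partner, the capture share reckoned above gives 0.00576 M, and that flask holds 0.00576 M of intermediate A.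

(Readings and results are calculated with constants of no real substance; scatter was added.)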